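**Retrosynthetic overview**
1. The benzo ring, its C7 methyl and the benzylic carbon of the side chain are bought intact as 2,3-dimethylbenzoic acid (1); the other five chain carbons come from 4-bromo-2-methylbut-1-ene (2) by lateral alkylation, giving acid 3.
2. Acid 3 is converted to the aryl diazomethyl ketone 4; the siloxyalkyne 6 (from ethyl isobutyrate, 5) carries the isopropyl group and the C2 oxygen.
3. Key step (the only ring-forming event): photo-Wolff rearrangement of 4 to an aryl ketene, [2+2] with 6, 4π opening, then 6π closure onto the benzene ring, which is dearomatised and then re-aromatises to naphthol 7.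
4. Desilylation with aerobic oxidative dearomatisation of 7 gives salvipisone (8); acetylation gives acetylsalvipisone (9).

Assumption: the target SMILES contains no stereocentre and no stereogenic double bond, so the molecule is achiral and no enantiocontrol is needed; compounds 1, 2 and 5 are taken as commercial.

**Step 1**
Reactants: 1, 2,3-dimethylbenzoic acid; 2, 4-bromo-2-methylbut-1-ene
Product: 3, 3-methyl-2-(4-methylpent-4-en-1-yl)benzoic acid
Conditions: LDA (2.2 equiv), THF, −78 → 0 °C, 1 h; then 2 (1.2 equiv), −78 °C → rt; dilute HCl workup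
Reagents that add atoms: none beyond reactant 2 (C=C(C)CCBr)
Why: Carboxylate-directed lateral (benzylic) lithiation deprotonates only the ortho 2-methyl group (dilithio o-quinodimethane-type dienediolate; the 3-methyl is not conjugated to the carboxylate), and the soft benzylic anion is alkylated by the primary bromide (SN2).

**Step 2**
Reactants: 3, 3-methyl-2-(4-methylpent-4-en-1-yl)benzoic acid
Product: 4, 2-diazo-1-[3-methyl-2-(4-methylpent-4-en-1-yl)phenyl]ethan-1-one
Conditions: NaH (1.0 equiv), THF; (COCl)2, cat. DMF, 0 °C → rt; concentrate; then CH2N2 (3 equiv), Et2O, 0 °C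
Reagents that add atoms: diazomethane, C=[N+]=[N-]
Why: Acylation of diazomethane by the acid chloride (first half of the Arndt–Eistert sequence); making the chloride from the sodium carboxylate avoids free HCl, so the 1,1-disubstituted alkene is not hydrochlorinated.

**Step 3**
Reactants: 5, ethyl 2-methylpropanoate (ethyl isobutyrate)
Product: 6, triisopropyl[(3-methylbut-1-yn-1-yl)oxy]silane (i-Pr–C≡C–OTIPS)
Conditions: CH2Br2, LiTMP, THF, −78 °C; add 5; then n-BuLi (excess), −78 °C → rt; then TIPSCl, −78 °C → rt
Reagents that add atoms: dibromomethane, BrCBr (one carbon); triisopropylsilyl chloride, CC(C)[Si](Cl)(C(C)C)C(C)C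
Why: Kowalski ester homologation: LiCHBr2 adds to the ester, Br/Li exchange and carbenoid rearrangement give the lithium ynolate, which the bulky silyl chloride traps on oxygen.

**Step 4 (key step)**
Reactants: 4, 2-diazo-1-[3-methyl-2-(4-methylpent-4-en-1-yl)phenyl]ethan-1-one; 6, triisopropyl[(3-methylbut-1-yn-1-yl)oxy]silane (1.5 equiv)
Product: 7, 2-isopropyl-6-methyl-5-(4-methylpent-4-en-1-yl)-3-[(triisopropylsilyl)oxy]naphthalen-1-ol
Conditions: hv (254 nm, Vycor), degassed ClCH2CH2Cl (0.3 M), rt, 6 h; then 80 °C, 3 h
Reagents that add atoms: none (N2 is lost)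
Why: Danheiser photochemical benzannulation. Photo-Wolff rearrangement gives the aryl ketene, which undergoes regioselective [2+2] with the ynol ether (the i-Pr-bearing carbon bonds to the ketene C=O). The resulting 4-aryl-cyclobutenone opens (4π) to a dienylketene that closes (6π) onto the only free ortho carbon of the benzene ring, and tautomerisation gives the naphthol. This places i-Pr next to the new OH, OTIPS next to C4–H, and C4–H peri to the side chain.

**Step 5**
Reactants: 7, the silyloxy-naphthol from step 4
Product: 8, 2-hydroxy-3-isopropyl-7-methyl-8-(4-methylpent-4-en-1-yl)naphthalene-1,4-dione (salvipisone)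
Conditions: TBAF (2 equiv), THF, O2 (1 atm), rt; then 1 M HCl
Reagents that add atoms: dioxygen, O=O
Why: Fluoride desilylation releases the electron-rich naphthalene-1,3-diol(ate), which autoxidises at the free C4 position (para to O-1, ortho to O-3) to the 2-hydroxy-1,4-quinone (oxidative dearomatisation); the isolated alkene is inert.

**Step 6**
Reactants: 8, salvipisone
Product: 9, acetylsalvipisone, 3-isopropyl-7-methyl-8-(4-methylpent-4-en-1-yl)-1,4-dioxo-1,4-dihydronaphthalen-2-yl acetate
Conditions: Ac2O, pyridine, cat. DMAP, CH2Cl2, 0 °C → rt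
Reagents that add atoms: acetic anhydride, CC(=O)OC(C)=O
Why: O-acylation of the acidic hydroxyquinone (vinylogous acid) under standard nucleophilic-catalysis conditions; no other nucleophilic group is present.

**Compound list**
1 | 2,3-dimethylbenzoic acid | Cc1cccc(C(=O)O)c1C | starting material
2 | 4-bromo-2-methylbut-1-ene | C=C(C)CCBr | starting material
3 | 3-methyl-2-(4-methylpent-4-en-1-yl)benzoic acid | C=C(C)CCCc1c(C)cccc1C(=O)O | intermediate
4 | 2-diazo-1-[3-methyl-2-(4-methylpent-4-en-1-yl)phenyl]ethan-1-one | C=C(C)CCCc1c(C)cccc1C(=O)C=[N+]=[N-] | intermediate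
5 | ethyl 2-methylpropanoate | CCOC(=O)C(C)C | starting material
6 | triisopropyl[(3-methylbut-1-yn-1-yl)oxy]silane | CC(C)C#CO[Si](C(C)C)(C(C)C)C(C)C | intermediate
7 | 2-isopropyl-6-methyl-5-(4-methylpent-4-en-1-yl)-3-[(triisopropylsilyl)oxy]naphthalen-1-ol | C=C(C)CCCc1c(C)ccc2c(O)c(C(C)C)c(O[Si](C(C)C)(C(C)C)C(C)C)cc12 | intermediate
8 | salvipisone, 2-hydroxy-3-isopropyl-7-methyl-8-(4-methylpent-4-en-1-yl)naphthalene-1,4-dione | C=C(C)CCCc1c(C)ccc2c1C(=O)C(O)=C(C(C)C)C2=O | intermediate
9 | acetylsalvipisone (achiral) | C=C(C)CCCc1c(C)ccc2c1C(=O)C(OC(C)=O)=C(C(C)C)C2=O | target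

**Step count**
Total steps: 6. Longest linear sequence: 5 (steps 1, 2, 4, 5, 6; step 3 is a one-step side branch).

**Steps most likely to fail, with fallbacks**
1. Step 4 (photochemical benzannulation; the aryl ketene is ortho-hindered, and benzylic C–H insertion or ester formation may compete). Fallback: build the quinone ring by a squarate (Moore) ring expansion. Dimethyl squarate with i-PrMgCl then TFAA gives 3-isopropyl-4-methoxycyclobutene-1,2-dione. Add the aryllithium from 1-bromo-3-methyl-2-(4-methylpent-4-enyl)benzene, heat in refluxing p-xylene, oxidise in air, then hydrolyse the methyl ether with KOH to reach 8.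
2. Step 1 (E2 of the homoallylic bromide to isoprene, or incomplete dianion formation). Fallback: reverse the polarity. Couple 2,6-dibromobenzyl bromide with (3-methylbut-3-enyl)MgBr (Li2CuCl4 cat.), desymmetrise the dibromide by mono Br/Li exchange and MeI, then a second Br/Li exchange and CO2 to give 3.
3. Step 5 (one-pot desilylation and autoxidation may over-oxidise or stall at the diol). Fallback: oxidise first, as the silyl ether, with a one-electron oxidant (Fremy's salt or salcomine/O2, para-oxidation of the free 1-naphthol) to the 2-silyloxy-1,4-quinone, then desilylate with HF·pyridine.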